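**Target:** (6R,3'R,6'R)-3'-hydroxy-ε,ε-caroten-3-one. Both ε rings are 6R; the hydroxy ring is 3'R with OH trans to the chain (the lactucaxanthin end group); all nine chain double bonds are E.

## Retrosynthetic overview

1. Target ⇐ C2-symmetric lactucaxanthin by oxidising one of its two identical allylic carbinols in the last step (MnO2), so the base-labile 3-oxo ring never meets a base.
2. Lactucaxanthin ⇐ two-directional double Wittig reaction: one C15 phosphonium salt used twice plus the C10 trienedial (C11=C12 and C11'=C12').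
3. C15 unit ⇐ C6–C7 bond by a phosphine-directed syn-SN2' substitution of a cyclohexenyl ester with a C6 dienyl metal; the C4 carbinol configuration is relayed to C6 (key step, in place of resolved α-ionone end groups).
4. Cyclohexenyl ester ⇐ ketoisophorone by asymmetric transfer hydrogenation (sets C3), anti epoxidation and Wharton transposition.
5. Ring order: no ring is formed in the route; both six-membered rings come intact from ketoisophorone through the single C15 unit and are joined to the chain at the same time in the double Wittig step.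

Ring positions use carotenoid numbering: C1 = CMe2, C3 = oxygen-bearing carbon, C5 = methyl-bearing alkene carbon, C6 = carbon carrying the chain.

Assumption: in step 1 the (R,R)-TsDPEN ligand is taken to give the (R)-alcohol by analogy with aryl ketones (alkene in the place of the arene); if the sense is opposite, the (S,S)-ligand is used and nothing else changes.

## Route

Step 1
Reactants: 1 ketoisophorone (2,6,6-trimethylcyclohex-2-ene-1,4-dione)
Product: 2 (4R)-4-hydroxy-2,6,6-trimethylcyclohex-2-en-1-one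
Conditions: RuCl[(R,R)-TsDPEN](p-cymene) (1 mol %), KOH (2 mol %), i-PrOH, 25 °C
Reagents that add atoms: none
Why: Noyori-type asymmetric transfer hydrogenation reduces only the unhindered C4 carbonyl (C1 sits between a quaternary carbon and the methyl-bearing alkene carbon), and the ligand's alkenyl/alkyl discrimination sets the (R)-carbinol that becomes C3' of the target.

Step 2
Reactants: 2 (4R)-4-hydroxy-2,6,6-trimethylcyclohex-2-en-1-one
Product: 3 (4R)-4-[(tert-butyldimethylsilyl)oxy]-2,6,6-trimethylcyclohex-2-en-1-one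
Conditions: TBSCl, imidazole, DMF, 25 °C
Reagents that add atoms: tert-butyldimethylsilyl chloride, CC(C)(C)[Si](C)(C)Cl
Why: Standard silyl ether formation that protects the carbinol and supplies the bulky group that steers the next step.

Step 3
Reactants: 3 (4R)-4-[(tert-butyldimethylsilyl)oxy]-2,6,6-trimethylcyclohex-2-en-1-one
Product: 4 (1S,5R,6S)-5-[(tert-butyldimethylsilyl)oxy]-1,3,3-trimethyl-7-oxabicyclo[4.1.0]heptan-2-one (epoxide trans to OTBS)
Conditions: 30% aq. H2O2, NaOH (0.2 equiv), MeOH, 0 °C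
Reagents that add atoms: hydrogen peroxide, OO
Why: Weitz–Scheffer nucleophilic epoxidation in which hydroperoxide adds to the β-carbon on the face opposite the neighbouring silyloxy group, fixing the C4–O bond trans to C3–O.

Step 4
Reactants: 4 (1S,5R,6S)-5-[(tert-butyldimethylsilyl)oxy]-1,3,3-trimethyl-7-oxabicyclo[4.1.0]heptan-2-one
Product: 6 (1R,6R)-6-[(tert-butyldimethylsilyl)oxy]-2,4,4-trimethylcyclohex-2-en-1-ol (OH trans to OTBS), via epoxy hydrazone 5 (not isolated)
Conditions: N2H4·H2O (3 equiv), AcOH (0.3 equiv), MeOH, 0 to 25 °C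
Reagents that add atoms: none
Why: Wharton transposition, in which the hydrazone opens the epoxide to a vinyl diazene that loses N2, moving the alkene to C5=C6 while the C4–O bond is never broken and so stays trans to OTBS.

Step 5
Reactants: 6 (1R,6R)-6-[(tert-butyldimethylsilyl)oxy]-2,4,4-trimethylcyclohex-2-en-1-ol
Product: 7 (1R,6R)-6-[(tert-butyldimethylsilyl)oxy]-2,4,4-trimethylcyclohex-2-en-1-yl 2-(diphenylphosphanyl)benzoate
Conditions: 2-(Ph2P)C6H4CO2H, dicyclohexylcarbodiimide, DMAP (10 mol %), CH2Cl2, 25 °C, argon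
Reagents that add atoms: 2-(diphenylphosphanyl)benzoic acid, OC(=O)c1ccccc1P(c1ccccc1)c1ccccc1
Why: Steglich esterification with retention at the carbinol installs the o-DPPB group, which is both leaving group and phosphine director for the key step.

Step 6
Reactants: 8 (2E)-3-methylpent-2-en-4-yn-1-ol
Product: 9 triethyl{[(2E)-3-methylpent-2-en-4-yn-1-yl]oxy}silane
Conditions: TESCl, imidazole, CH2Cl2, 0 °C
Reagents that add atoms: chlorotriethylsilane, CC[Si](CC)(CC)Cl
Why: Silylation gives a primary allylic TES ether that survives organometallic steps yet can later be removed in the presence of the secondary TBS ether.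

Step 7
Reactants: 9 triethyl{[(2E)-3-methylpent-2-en-4-yn-1-yl]oxy}silane
Product: 11 triethyl{[(2E,4E)-5-bromo-3-methylpenta-2,4-dien-1-yl]oxy}silane, via dienylzirconocene chloride 10 (not isolated)
Conditions: Cp2Zr(H)Cl, THF, 25 °C, dark; then N-bromosuccinimide, 0 °C
Reagents that add atoms: N-bromosuccinimide, BrN1C(=O)CCC1=O
Why: Hydrozirconation adds Zr–H syn across the terminal alkyne with zirconium at the terminal carbon, and bromination cleaves the C–Zr bond with retention to give the (E)-alkenyl bromide.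

Step 8
Reactants: 7 (1R,6R)-6-[(tert-butyldimethylsilyl)oxy]-2,4,4-trimethylcyclohex-2-en-1-yl 2-(diphenylphosphanyl)benzoate, 11 triethyl{[(2E,4E)-5-bromo-3-methylpenta-2,4-dien-1-yl]oxy}silane
Product: 14 triethyl{[(2E,4E)-5-[(1R,4R)-4-[(tert-butyldimethylsilyl)oxy]-2,6,6-trimethylcyclohex-2-en-1-yl]-3-methylpenta-2,4-dien-1-yl]oxy}silane, via dienyllithium 12 (not isolated), via dienylmagnesium bromide 13 (not isolated)
Conditions: 11, t-BuLi (2 equiv), Et2O, −78 °C; MgBr2·OEt2, −78 to 0 °C; then added over 1 h to 7 and CuBr·SMe2 (20 mol %), Et2O, 0 to 25 °C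
Reagents that add atoms: none
Why: Proposed new method: the phosphine of the o-DPPB ester binds the dienylcopper formed from 13 and CuBr·SMe2, so copper attacks C6 on the face of the leaving group (syn-SN2') and reductive elimination forms the C6–C7 bond there, relaying the C4 configuration to C6 (chain trans to OTBS) with retention of the diene geometry; the closest known reaction type is the o-DPPB-directed copper-mediated syn-SN2' allylic substitution with alkyl- and arylmagnesium halides, here extended to a dienylmagnesium reagent and to a γ-carbon next to a quaternary centre.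

Step 9
Reactants: 14 triethyl{[(2E,4E)-5-[(1R,4R)-4-[(tert-butyldimethylsilyl)oxy]-2,6,6-trimethylcyclohex-2-en-1-yl]-3-methylpenta-2,4-dien-1-yl]oxy}silane
Product: 15 (2E,4E)-5-[(1R,4R)-4-[(tert-butyldimethylsilyl)oxy]-2,6,6-trimethylcyclohex-2-en-1-yl]-3-methylpenta-2,4-dien-1-ol
Conditions: PPTS (10 mol %), MeOH, 0 °C
Reagents that add atoms: none
Why: Acid-catalysed methanolysis removes the primary TES ether far faster than the hindered secondary TBS ether, so only C11–OH is freed.

Step 10
Reactants: 15 (2E,4E)-5-[(1R,4R)-4-[(tert-butyldimethylsilyl)oxy]-2,6,6-trimethylcyclohex-2-en-1-yl]-3-methylpenta-2,4-dien-1-ol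
Product: 17 {(2E,4E)-5-[(1R,4R)-4-[(tert-butyldimethylsilyl)oxy]-2,6,6-trimethylcyclohex-2-en-1-yl]-3-methylpenta-2,4-dien-1-yl}triphenylphosphonium bromide, via allylic bromide 16 (not isolated)
Conditions: CBr4, PPh3 (1.2 equiv each), CH2Cl2, 0 °C; then PPh3 (1.5 equiv), 25 °C; precipitation from Et2O
Reagents that add atoms: triphenylphosphine, c1ccc(cc1)P(c1ccccc1)c1ccccc1; carbon tetrabromide, BrC(Br)(Br)Br
Why: Appel bromination under neutral conditions followed by SN2 quaternisation of PPh3 by the primary allylic bromide, leaving the ring silyl ether and both stereocentres untouched.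

Step 11
Reactants: 17 the C15 phosphonium bromide (2.1 equiv), 18 (2E,4E,6E)-2,7-dimethylocta-2,4,6-trienedial
Product: 21 (3R,6R,3'R,6'R)-3,3'-bis[(tert-butyldimethylsilyl)oxy]-ε,ε-carotene (all-E), via phosphorus ylide 19 (not isolated), via C25 apo-aldehyde 20 (not isolated)
Conditions: NaOMe (2.2 equiv), MeOH/CH2Cl2, 0 to 25 °C, dark; then n-heptane, reflux; crystallisation
Reagents that add atoms: none
Why: Two-directional double Wittig olefination in which the semi-stabilised allylic ylide gives mainly the E alkenes at C11=C12 and C11'=C12', heating converges residual Z isomers to all-E, and no stereocentre is involved.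

Step 12
Reactants: 21 (3R,6R,3'R,6'R)-3,3'-bis[(tert-butyldimethylsilyl)oxy]-ε,ε-carotene
Product: 22 lactucaxanthin, (3R,6R,3'R,6'R)-ε,ε-carotene-3,3'-diol
Conditions: TBAF, THF, 25 °C, dark, argon
Reagents that add atoms: none
Why: Fluoride-driven desilylation of both allylic silyl ethers; with no carbonyl yet in the molecule the doubly allylic C6–H centres are not at risk.

Step 13
Reactants: 22 lactucaxanthin, (3R,6R,3'R,6'R)-ε,ε-carotene-3,3'-diol
Product: 23 (6R,3'R,6'R)-3'-hydroxy-ε,ε-caroten-3-one (target)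
Conditions: activated MnO2 (added in portions), acetone, 25 °C, dark, stopped near half conversion (HPLC); chromatography, recovered 22 recycled
Reagents that add atoms: none
Why: Allylic alcohol oxidation with MnO2 under neutral heterogeneous conditions; the C2 symmetry of 22 makes oxidation of either hydroxyl give the same mono-ketone (statistical limit about half per pass), and the C6 centre γ to the new ketone is not exposed to base.

## Compound list

1 | ketoisophorone (2,6,6-trimethylcyclohex-2-ene-1,4-dione) | CC1=CC(=O)CC(C)(C)C1=O | starting material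
2 | (4R)-4-hydroxy-2,6,6-trimethylcyclohex-2-en-1-one | CC1=C[C@H](O)CC(C)(C)C1=O | intermediate
3 | (4R)-4-[(tert-butyldimethylsilyl)oxy]-2,6,6-trimethylcyclohex-2-en-1-one | CC1=C[C@H](O[Si](C)(C)C(C)(C)C)CC(C)(C)C1=O | intermediate
4 | (1S,5R,6S)-5-[(tert-butyldimethylsilyl)oxy]-1,3,3-trimethyl-7-oxabicyclo[4.1.0]heptan-2-one | C[C@]12O[C@H]1[C@H](O[Si](C)(C)C(C)(C)C)CC(C)(C)C2=O | intermediate
5 | hydrazone of 4 (not isolated) | C[C@]12O[C@H]1[C@H](O[Si](C)(C)C(C)(C)C)CC(C)(C)C2=NN | intermediate
6 | (1R,6R)-6-[(tert-butyldimethylsilyl)oxy]-2,4,4-trimethylcyclohex-2-en-1-ol | CC1=CC(C)(C)C[C@@H](O[Si](C)(C)C(C)(C)C)[C@@H]1O | intermediate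
7 | (1R,6R)-6-[(tert-butyldimethylsilyl)oxy]-2,4,4-trimethylcyclohex-2-en-1-yl 2-(diphenylphosphanyl)benzoate | CC1=CC(C)(C)C[C@@H](O[Si](C)(C)C(C)(C)C)[C@@H]1OC(=O)c1ccccc1P(c1ccccc1)c1ccccc1 | intermediate
8 | (2E)-3-methylpent-2-en-4-yn-1-ol | C#C/C(C)=C/CO | starting material
9 | triethyl{[(2E)-3-methylpent-2-en-4-yn-1-yl]oxy}silane | C#C/C(C)=C/CO[Si](CC)(CC)CC | intermediate
10 | chlorobis(cyclopentadienyl)[(1E,3E)-3-methyl-5-(triethylsilyloxy)penta-1,3-dien-1-yl]zirconium (not isolated) | CC[Si](CC)(CC)OC/C=C(C)/C=C/[Zr](Cl)(C1C=CC=C1)C1C=CC=C1 | intermediate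
11 | triethyl{[(2E,4E)-5-bromo-3-methylpenta-2,4-dien-1-yl]oxy}silane | CC[Si](CC)(CC)OC/C=C(C)/C=C/Br | intermediate
12 | [(1E,3E)-3-methyl-5-(triethylsilyloxy)penta-1,3-dien-1-yl]lithium (not isolated) | CC[Si](CC)(CC)OC/C=C(C)/C=C/[Li] | intermediate
13 | [(1E,3E)-3-methyl-5-(triethylsilyloxy)penta-1,3-dien-1-yl]magnesium bromide (not isolated) | CC[Si](CC)(CC)OC/C=C(C)/C=C/[Mg]Br | intermediate
14 | triethyl{[(2E,4E)-5-[(1R,4R)-4-[(tert-butyldimethylsilyl)oxy]-2,6,6-trimethylcyclohex-2-en-1-yl]-3-methylpenta-2,4-dien-1-yl]oxy}silane | CC[Si](CC)(CC)OC/C=C(C)/C=C/[C@H]1C(C)=C[C@H](O[Si](C)(C)C(C)(C)C)CC1(C)C | intermediate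
15 | (2E,4E)-5-[(1R,4R)-4-[(tert-butyldimethylsilyl)oxy]-2,6,6-trimethylcyclohex-2-en-1-yl]-3-methylpenta-2,4-dien-1-ol | OC/C=C(C)/C=C/[C@H]1C(C)=C[C@H](O[Si](C)(C)C(C)(C)C)CC1(C)C | intermediate
16 | allylic bromide of 15 (not isolated) | BrC/C=C(C)/C=C/[C@H]1C(C)=C[C@H](O[Si](C)(C)C(C)(C)C)CC1(C)C | intermediate
17 | {(2E,4E)-5-[(1R,4R)-4-[(tert-butyldimethylsilyl)oxy]-2,6,6-trimethylcyclohex-2-en-1-yl]-3-methylpenta-2,4-dien-1-yl}triphenylphosphonium bromide | [Br-].c1ccccc1[P+](c1ccccc1)(c1ccccc1)C/C=C(C)/C=C/[C@H]1C(C)=C[C@H](O[Si](C)(C)C(C)(C)C)CC1(C)C | intermediate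
18 | (2E,4E,6E)-2,7-dimethylocta-2,4,6-trienedial | O=C/C(C)=C/C=C/C=C(C)/C=O | starting material
19 | ylide of 17 (not isolated) | c1ccccc1P(c1ccccc1)(c1ccccc1)=C/C=C(C)/C=C/[C@H]1C(C)=C[C@H](O[Si](C)(C)C(C)(C)C)CC1(C)C | intermediate
20 | (3R,6R)-3-[(tert-butyldimethylsilyl)oxy]-12'-apo-ε-caroten-12'-al, all-E (not isolated) | O=C/C(C)=C/C=C/C=C(C)/C=C/C=C(C)/C=C/[C@H]1C(C)=C[C@H](O[Si](C)(C)C(C)(C)C)CC1(C)C | intermediate
21 | (3R,6R,3'R,6'R)-3,3'-bis[(tert-butyldimethylsilyl)oxy]-ε,ε-carotene | CC1=C[C@H](O[Si](C)(C)C(C)(C)C)CC(C)(C)[C@H]1/C=C/C(C)=C/C=C/C(C)=C/C=C/C=C(C)/C=C/C=C(C)/C=C/[C@H]1C(C)=C[C@H](O[Si](C)(C)C(C)(C)C)CC1(C)C | intermediate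
22 | lactucaxanthin, (3R,6R,3'R,6'R)-ε,ε-carotene-3,3'-diol | CC1=C[C@H](O)CC(C)(C)[C@H]1/C=C/C(C)=C/C=C/C(C)=C/C=C/C=C(C)/C=C/C=C(C)/C=C/[C@H]1C(C)=C[C@H](O)CC1(C)C | intermediate
23 | (6R,3'R,6'R)-3'-hydroxy-ε,ε-caroten-3-one | CC1=CC(=O)CC(C)(C)[C@H]1/C=C/C(C)=C/C=C/C(C)=C/C=C/C=C(C)/C=C/C=C(C)/C=C/[C@H]1C(C)=C[C@H](O)CC1(C)C | target

## Step count and risks

Total steps: 13. Longest linear sequence: 11 steps (1 → 2 → 3 → 4 → 6 → 7 → 14 → 15 → 17 → 21 → 22 → 23; steps 1–5 and 8–13). The side branch 8 → 9 → 11 is 2 steps.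

**Most likely to fail, with fallbacks**

Step 8 (directed syn-SN2' with a dienyl nucleophile). The γ-carbon is next to the CMe2 centre, and the reactive conformer needs the leaving group pseudoaxial, which forces the trans OTBS axial against a ring methyl. Attack at the ester carbonyl or at C4 could compete. The fallback sets out from 6 and comes back at 14. A Mitsunobu esterification of 6 with picolinic acid (PPh3, DIAD, THF, 0 °C) inverts the carbinol and gives the cis picolinate F3. F3 is then treated with dienylmagnesium bromide 13 and CuBr·SMe2 in THF/Et2O at −40 °C. This is the undirected, chelation-activated anti-SN2' pathway; from the inverted ester it delivers the chain to the same face of C6, and in the cis series the leaving group is pseudoaxial without any diaxial penalty.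

Step 4 (Wharton transposition at a ketone flanked by two fully substituted carbons). Hydrazone formation may be slow, and hydrazine may instead open the epoxide. The fallback sets out from 4 and comes back at 6. The ketone is reduced with NaBH4/CeCl3·7H2O in MeOH to the epoxy alcohol F1 (either carbinol epimer serves). F1 is acylated with PhOC(S)Cl, DMAP and pyridine to the O-phenyl thionocarbonate F2. F2 is heated with Bu3SnH and AIBN in benzene: the C6 radical opens the epoxide by C–O scission and the resulting alkoxy radical is reduced, giving 6 with the C4–O bond again untouched. This is a radical fragmentation in place of the diazene pathway.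

Step 13 (statistical mono-oxidation). It cannot exceed about half conversion to product per pass, and separating diol, mono-ketone and diketone on a light- and air-sensitive polyene may be lossy. The fallback sets out from 17 and 18 and comes back at 23; it differentiates the two ends before the chain is complete. Ylide 19 from one equivalent of 17 is added to a threefold excess of 18, and the C25 apo-aldehyde 20 is isolated. TBAF in THF frees the hydroxy apo-aldehyde F4. A second Wittig reaction of F4 with ylide 19 (NaOMe, MeOH/CH2Cl2, then heating in heptane) gives the mono-silyl ether F5, which has a single free allylic hydroxyl. MnO2 in acetone oxidises that hydroxyl completely to the silylated ketone F6. TBAF buffered with AcOH in THF at 0 °C then removes the last silyl group without epimerising C6, giving 23.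

## Further compounds

F1 | step 4 | epoxy alcohol from reduction of the ketone of 4 (other centres as in 4, carbinol epimers) | C[C@]12O[C@H]1[C@H](O[Si](C)(C)C(C)(C)C)CC(C)(C)C2O
F2 | step 4 | O-phenyl thionocarbonate of F1 | C[C@]12O[C@H]1[C@H](O[Si](C)(C)C(C)(C)C)CC(C)(C)C2OC(=S)Oc1ccccc1
F3 | step 8 | (1S,6R)-6-[(tert-butyldimethylsilyl)oxy]-2,4,4-trimethylcyclohex-2-en-1-yl pyridine-2-carboxylate (ester cis to OTBS) | CC1=CC(C)(C)C[C@@H](O[Si](C)(C)C(C)(C)C)[C@H]1OC(=O)c1ccccn1
F4 | step 13 | (3R,6R)-3-hydroxy-12'-apo-ε-caroten-12'-al | O=C/C(C)=C/C=C/C=C(C)/C=C/C=C(C)/C=C/[C@H]1C(C)=C[C@H](O)CC1(C)C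
F5 | step 13 | (3R,6R,3'R,6'R)-3'-[(tert-butyldimethylsilyl)oxy]-ε,ε-caroten-3-ol | CC1=C[C@H](O)CC(C)(C)[C@H]1/C=C/C(C)=C/C=C/C(C)=C/C=C/C=C(C)/C=C/C=C(C)/C=C/[C@H]1C(C)=C[C@H](O[Si](C)(C)C(C)(C)C)CC1(C)C
F6 | step 13 | (6R,3'R,6'R)-3'-[(tert-butyldimethylsilyl)oxy]-ε,ε-caroten-3-one | CC1=CC(=O)CC(C)(C)[C@H]1/C=C/C(C)=C/C=C/C(C)=C/C=C/C=C(C)/C=C/C=C(C)/C=C/[C@H]1C(C)=C[C@H](O[Si](C)(C)C(C)(C)C)CC1(C)C
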